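Both halves of this C4→C6′ linked bis-flavan-3-ol are (2R,3S)-fisetinidol units, so one flavanonol, 9, serves twice. Its pyranone ring is cut at the two opposite bonds O1–C8a and C2–C3: aldehyde 6 brings O1=C2 with ring B, and an α-benzyloxy 2-fluoroacetophenone enol silane brings C3–C4–C4a–C8a with ring A. In one flask an enantioselective Mukaiyama aldol joins C2 to C3 and the freed alkoxide displaces fluoride at C8a, exploiting the C4 carbonyl that sits ortho to C8a on ring A. Reduction, bromine capping of ring A and a Friedel–Crafts union of C4 with C6′ complete the skeleton.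

Key step: step 3

Numbering: flavan numbering is used for both units (O1, C2, C3, C4, C4a, C5 to C8, C8a; ring B carbons primed). The unit bonded through its C4 is the upper unit (from 11); the unit with a C4 methylene whose ring B carries it at C6′ is the lower unit (from 12).
Assumption: the acyloxyborane made from the (2S,3S)-tartrate is taken to expose the Si face of aldehyde 6 (giving 2R); if its sense is the reverse, the catalyst from the (2R,3R)-acid is used and nothing else changes.

Step 1
Reactants: 1 4-(benzyloxy)-1-bromo-2-fluorobenzene; 2 2-(benzyloxy)-N-methoxy-N-methylacetamide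
Product: 4 2-(benzyloxy)-1-[4-(benzyloxy)-2-fluorophenyl]ethan-1-one, via arylmagnesium chloride 3 (not isolated)
Conditions: iPrMgCl·LiCl, THF, −15 °C; then 2, −15 to 0 °C; aqueous NH4Cl
Reagents that add atoms: none
Why: Bromine–magnesium exchange, helped by the ortho fluorine, followed by Weinreb ketone synthesis should stop at the ketone because the chelated tetrahedral adduct survives until work-up.

Step 2
Reactants: 4 2-(benzyloxy)-1-[4-(benzyloxy)-2-fluorophenyl]ethan-1-one
Product: 5 (Z)-{[2-(benzyloxy)-1-[4-(benzyloxy)-2-fluorophenyl]ethenyl]oxy}trimethylsilane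
Conditions: TMSOTf, Et3N, CH2Cl2, 0 °C
Reagents that add atoms: trimethylsilyl triflate, C[Si](C)(C)OS(=O)(=O)C(F)(F)F
Why: Soft enolization and O-silylation at the only enolizable carbon should give the Z enol silane, in which the fluoroaryl ring lies cis to hydrogen and not to the benzyloxy group.

Step 3
Reactants: 5 (Z)-enol silane; 6 3,4-bis(benzyloxy)benzaldehyde
Product: 9 (2R,3R)-3,7-bis(benzyloxy)-2-[3,4-bis(benzyloxy)phenyl]chroman-4-one, via silyl aldol 7 (not isolated), via 2,3-cis flavanonol 8 (not isolated)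
Conditions: acyloxyborane from (2S,3S)-2-O-(2,6-diisopropoxybenzoyl)tartaric acid and BH3·THF (20 mol %), EtCN, −78 °C; then TBAF (1.2 equiv), THF, −78 to 0 °C; then DBU (0.2 equiv), 20 °C
Reagents that add atoms: none
Why: The boron Lewis acid binds aldehyde 6 and the enol silane adds through an open transition state (Mukaiyama aldol), forming C2–C3 and passing silicon to O1; fluoride then frees the O1 alkoxide, which adds to C8a and expels fluoride through a Meisenheimer anion delocalized through C4a into the C4 carbonyl (intramolecular SNAr), forming O1–C8a. The closest known reaction type is a catalytic enantioselective Mukaiyama aldol coupled with an SNAr O-arylation ortho to an acyl group, together a formal [4+2] annulation across the two opposite bonds of the pyranone ring. The one ring closes by a 6-endo-trig addition at C8a, the acceptor bond C8a=C4a lying inside the new ring as in an oxa-Michael closure, followed by loss of fluoride. C2 is set by the chiral catalyst, which exposes the Si face of the aldehyde (2R); C3 is first set syn by the open transition state and is then epimerized by DBU through the C4 enolate to the diequatorial 2,3-trans isomer (3R), so both aldol diastereomers converge on 9. The step needs face selectivity at the aldehyde and ring closure faster than retro-aldol cleavage: the ortho C4 carbonyl activates the single C–F carbon, the benzyl ether on O3 blocks the competing five-membered closure, and the low temperature of the fluoride stage holds back retro-aldol.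

Step 4
Reactants: 9 (2R,3R)-3,7-bis(benzyloxy)-2-[3,4-bis(benzyloxy)phenyl]chroman-4-one
Product: 10 (2R,3S,4R)-3,7-bis(benzyloxy)-2-[3,4-bis(benzyloxy)phenyl]chroman-4-ol
Conditions: NaBH4, THF/MeOH, 0 °C
Reagents that add atoms: none
Why: Borohydride reduction of the ketone should deliver hydride axially to the all-equatorial chromanone and give the equatorial 4-hydroxyl trans to O3 (4R), although either C4 epimer would serve because C4 is ionized in steps 6 and 7.

Step 5
Reactants: 10 (2R,3S,4R)-3,7-bis(benzyloxy)-2-[3,4-bis(benzyloxy)phenyl]chroman-4-ol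
Product: 11 (2R,3S,4R)-3,7-bis(benzyloxy)-2-[3,4-bis(benzyloxy)phenyl]-6,8-dibromochroman-4-ol
Conditions: NBS (2.05 equiv), CH2Cl2, −40 to 0 °C
Reagents that add atoms: N-bromosuccinimide, O=C1CCC(=O)N1Br
Why: Electrophilic aromatic bromination should take C6 and C8 of ring A, the only carbons ortho or para to two ether oxygens, before it touches ring B, and the two bromines then cap the ring A positions that would otherwise outcompete ring B as nucleophiles in step 7.

Step 6
Reactants: 11 (2R,3S,4R)-3,7-bis(benzyloxy)-2-[3,4-bis(benzyloxy)phenyl]-6,8-dibromochroman-4-ol (about three quarters of the batch)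
Product: 12 (2R,3S)-3,7-bis(benzyloxy)-2-[3,4-bis(benzyloxy)phenyl]-6,8-dibromochromane
Conditions: Et3SiH (10 equiv), CF3CO2H, CH2Cl2, −20 to 0 °C, 0.02 M
Reagents that add atoms: none
Why: Ionic hydrogenation should remove the benzylic hydroxyl, since the C4 cation, stabilized by O1 and by the para 7-benzyloxy group, is trapped by excess silane faster than by an arene at high dilution, and C2 and C3 are not involved.

Step 7
Reactants: 11 (2R,3S,4R)-3,7-bis(benzyloxy)-2-[3,4-bis(benzyloxy)phenyl]-6,8-dibromochroman-4-ol; 12 (2R,3S)-3,7-bis(benzyloxy)-2-[3,4-bis(benzyloxy)phenyl]-6,8-dibromochromane (3 equiv)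
Product: 13 (2R,3S,4R)-3,7-bis(benzyloxy)-2-[3,4-bis(benzyloxy)phenyl]-4-{4,5-bis(benzyloxy)-2-[(2R,3S)-3,7-bis(benzyloxy)-6,8-dibromochroman-2-yl]phenyl}-6,8-dibromochromane
Conditions: TMSOTf (0.2 equiv), 4 Å molecular sieves, CH2Cl2, −40 to −10 °C, slow addition of 11 to 12; excess 12 recovered
Reagents that add atoms: none
Why: Friedel–Crafts alkylation by the flavan-4-yl cation, formed from 11 with loss of water, should occur at C6′ of 12, which is para to the 3′-benzyloxy group and the most nucleophilic carbon left once ring A is capped. Attack anti to the 3-benzyloxy group sets the 3,4-trans (4R) centre, and because both partners come from 9 a minor enantiomer is carried mainly into a separable heterochiral diastereomer.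

Step 8
Reactants: 13 the tetrabromo octabenzyl dimer
Product: 14 (2R,3S,4R)-2-(3,4-dihydroxyphenyl)-4-{2-[(2R,3S)-3,7-dihydroxychroman-2-yl]-4,5-dihydroxyphenyl}chromane-3,7-diol
Conditions: H2 (1 atm), Pd(OH)2/C, Et3N, THF/MeOH/H2O, 20 °C
Reagents that add atoms: none
Why: Hydrogenolysis should cleave the eight benzyl ethers and the four aryl C–Br bonds in one operation, the amine taking up HBr so that the acid-sensitive C4–C6′ bond and the five stereocentres are left intact.

Compound list
1 | 4-(benzyloxy)-1-bromo-2-fluorobenzene | Fc1cc(OCc2ccccc2)ccc1Br | starting material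
2 | 2-(benzyloxy)-N-methoxy-N-methylacetamide | CON(C)C(=O)COCc1ccccc1 | starting material
3 | [4-(benzyloxy)-2-fluorophenyl]magnesium chloride (as its LiCl complex, not isolated) | Fc1cc(OCc2ccccc2)ccc1[Mg]Cl | intermediate
4 | 2-(benzyloxy)-1-[4-(benzyloxy)-2-fluorophenyl]ethan-1-one | O=C(COCc1ccccc1)c1ccc(OCc2ccccc2)cc1F | intermediate
5 | (Z)-{[2-(benzyloxy)-1-[4-(benzyloxy)-2-fluorophenyl]ethenyl]oxy}trimethylsilane | C[Si](C)(C)O/C(=C\OCc1ccccc1)c1ccc(OCc2ccccc2)cc1F | intermediate
6 | 3,4-bis(benzyloxy)benzaldehyde | O=Cc1ccc(OCc2ccccc2)c(OCc2ccccc2)c1 | starting material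
7 | (2S,3R)-2-(benzyloxy)-1-[4-(benzyloxy)-2-fluorophenyl]-3-[3,4-bis(benzyloxy)phenyl]-3-[(trimethylsilyl)oxy]propan-1-one (syn silyl aldol, not isolated) | O=C([C@@H](OCc1ccccc1)[C@H](O[Si](C)(C)C)c1ccc(OCc2ccccc2)c(OCc2ccccc2)c1)c1ccc(OCc2ccccc2)cc1F | intermediate
8 | (2R,3S)-3,7-bis(benzyloxy)-2-[3,4-bis(benzyloxy)phenyl]chroman-4-one (2,3-cis, not isolated) | O=C1[C@@H](OCc2ccccc2)[C@@H](c2ccc(OCc3ccccc3)c(OCc3ccccc3)c2)Oc2cc(OCc3ccccc3)ccc21 | intermediate
9 | (2R,3R)-3,7-bis(benzyloxy)-2-[3,4-bis(benzyloxy)phenyl]chroman-4-one (2,3-trans) | O=C1[C@H](OCc2ccccc2)[C@@H](c2ccc(OCc3ccccc3)c(OCc3ccccc3)c2)Oc2cc(OCc3ccccc3)ccc21 | intermediate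
10 | (2R,3S,4R)-3,7-bis(benzyloxy)-2-[3,4-bis(benzyloxy)phenyl]chroman-4-ol (2,3-trans-3,4-trans) | O[C@H]1[C@H](OCc2ccccc2)[C@@H](c2ccc(OCc3ccccc3)c(OCc3ccccc3)c2)Oc2cc(OCc3ccccc3)ccc21 | intermediate
11 | (2R,3S,4R)-3,7-bis(benzyloxy)-2-[3,4-bis(benzyloxy)phenyl]-6,8-dibromochroman-4-ol | O[C@H]1[C@H](OCc2ccccc2)[C@@H](c2ccc(OCc3ccccc3)c(OCc3ccccc3)c2)Oc2c(Br)c(OCc3ccccc3)c(Br)cc21 | intermediate
12 | (2R,3S)-3,7-bis(benzyloxy)-2-[3,4-bis(benzyloxy)phenyl]-6,8-dibromochromane | c1ccccc1COc1c(Br)cc2c(c1Br)O[C@H](c1ccc(OCc3ccccc3)c(OCc3ccccc3)c1)[C@@H](OCc1ccccc1)C2 | intermediate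
13 | (2R,3S,4R)-3,7-bis(benzyloxy)-2-[3,4-bis(benzyloxy)phenyl]-4-{4,5-bis(benzyloxy)-2-[(2R,3S)-3,7-bis(benzyloxy)-6,8-dibromochroman-2-yl]phenyl}-6,8-dibromochromane | c1ccccc1COc1c(Br)cc2c(c1Br)O[C@H](c1cc(OCc3ccccc3)c(OCc3ccccc3)cc1[C@@H]1c3cc(Br)c(OCc4ccccc4)c(Br)c3O[C@H](c3ccc(OCc4ccccc4)c(OCc4ccccc4)c3)[C@H]1OCc1ccccc1)[C@@H](OCc1ccccc1)C2 | intermediate
14 | (2R,3S,4R)-2-(3,4-dihydroxyphenyl)-4-{2-[(2R,3S)-3,7-dihydroxychroman-2-yl]-4,5-dihydroxyphenyl}chromane-3,7-diol | Oc1ccc2c(c1)O[C@H](c1cc(O)c(O)cc1[C@@H]1c3ccc(O)cc3O[C@H](c3ccc(O)c(O)c3)[C@H]1O)[C@@H](O)C2 | target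

Total step count: 8. Longest linear sequence: 8 (steps 1 to 8 in a line, because 12 is drawn from 11).

Steps most likely to fail

Step 3. Retro-aldol cleavage of the freed aldolate before ring closure would erode the configuration at C2, and the flavanonol enolate could open to the chalcone during the epimerization. The fallback sets out from 6 and returns at 9. Bought 1-[4-(benzyloxy)-2-hydroxyphenyl]ethan-1-one F1 is protected (MOMCl, iPr2NEt) as 1-[4-(benzyloxy)-2-(methoxymethoxy)phenyl]ethan-1-one F2. Claisen–Schmidt condensation of it with 6 (KOH, EtOH) should give the (E)-chalcone F3. Juliá–Colonna epoxidation (poly-L-leucine, urea–H2O2, DBU, THF) should give the (2R,3S)-epoxy ketone F4. HCl in MeOH then removes the acetal and lets the phenol open the epoxide at the benzylic carbon with inversion, giving the 2,3-trans 3-hydroxyflavanone F5. Benzyl 2,2,2-trichloroacetimidate with catalytic TfOH returns 9.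

Step 7. Ionization of the dibrominated 4-ol may be slow, ring B may be attacked at a carbon other than C6′, and the product may be alkylated further.

Step 8. Hydrogenolysis of the four C–Br bonds may stall as bromide poisons the catalyst, and long exposure may open the benzylic C2–O1 bonds. The fallback sets out from 13 and returns at 14. Bromine–lithium exchange (n-BuLi, THF, −78 °C; MeOH quench) removes the halogens first and gives the bromine-free octabenzyl ether F6, which is then hydrogenolysed over Pd(OH)2/C under neutral conditions.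

Further compounds
F1 | step 3 | 1-[4-(benzyloxy)-2-hydroxyphenyl]ethan-1-one | CC(=O)c1ccc(OCc2ccccc2)cc1O
F2 | step 3 | 1-[4-(benzyloxy)-2-(methoxymethoxy)phenyl]ethan-1-one | CC(=O)c1ccc(OCc2ccccc2)cc1OCOC
F3 | step 3 | (E)-1-[4-(benzyloxy)-2-(methoxymethoxy)phenyl]-3-[3,4-bis(benzyloxy)phenyl]prop-2-en-1-one | O=C(/C=C/c1ccc(OCc2ccccc2)c(OCc2ccccc2)c1)c1ccc(OCc2ccccc2)cc1OCOC
F4 | step 3 | [4-(benzyloxy)-2-(methoxymethoxy)phenyl]{(2R,3S)-3-[3,4-bis(benzyloxy)phenyl]oxiran-2-yl}methanone | O=C(c1ccc(OCc2ccccc2)cc1OCOC)[C@@H]1O[C@H]1c1ccc(OCc2ccccc2)c(OCc2ccccc2)c1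
F5 | step 3 | (2R,3R)-7-(benzyloxy)-2-[3,4-bis(benzyloxy)phenyl]-3-hydroxychroman-4-one | O=C1[C@H](O)[C@@H](c2ccc(OCc3ccccc3)c(OCc3ccccc3)c2)Oc2cc(OCc3ccccc3)ccc21
F6 | step 8 | bromine-free octabenzyl ether of 14 | c1ccccc1COc1ccc2c(c1)O[C@H](c1cc(OCc3ccccc3)c(OCc3ccccc3)cc1[C@@H]1c3ccc(OCc4ccccc4)cc3O[C@H](c3ccc(OCc4ccccc4)c(OCc4ccccc4)c3)[C@H]1OCc1ccccc1)[C@@H](OCc1ccccc1)C2
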